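**Retrosynthetic overview**

1. Target 18 ⇐ diol 16 by acylation of the secondary hydroxyl; 16 ⇐ trans-fused hydroxy ketone 15 by isopropyl addition to the C3 ketone (target numbering throughout: C1 and C2 are the CH2 groups of the five-membered ring, C3 the carbinol carbon, C3a the ring-fusion CH, C4 the ester-bearing carbon, C5=C6 the ring alkene, C8a the quaternary carbon).
2. 15 ⇐ bicyclic dienone 13 (C3=O, C3a=C4, C5=C6): nucleophilic epoxidation of the exocyclic enone and SmI2 cleavage of the C3a–O bond put OH on C4 and H on C3a.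
3. Key disconnection C1–C8a, closing the five-membered ring last: silicon-directed (allylsilane-terminated) Nazarov cyclisation of monocyclic vinyl cycloheptadienyl ketone 12. Enabling feature: the oxygen-bearing ring carbon C3 lies between C2 and C3a with the quaternary C8a 1,3 to it (a cyclopentanone, hence divinyl ketone, retron), and C4, attached to C3a and oxygenated in the target, can carry a silyl group that relays its configuration to C8a and then leaves as the C3a=C4 alkene.
4. 12 ⇐ seven-membered ring made first by ring-closing metathesis (C5=C6) of acyclic β-keto amide 8, then enol triflate/Negishi methylation (C8a–CH3) and vinyl Grignard addition to the Weinreb amide.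
5. All chirality comes from (2S)-but-3-yn-2-ol: hydrosilylation and Johnson–Claisen rearrangement give (S)-allylsilane 4. Ring order: seven-membered ring (step 5), then five-membered ring (step 9).

Key step: step 9

Remark on the chemistry: β-keto amides 8 and 9 are carried as mixtures at the carbon between the two carbonyl groups (partly enolised); that centre becomes sp2 in step 6, so it is drawn without configuration.

**Step 1**
Reactants: 1 (2S)-but-3-yn-2-ol
Product: 2 (2S,3E)-4-[dimethyl(phenyl)silyl]but-3-en-2-ol
Conditions: PhMe2SiH, Pt2[(CH2=CHSiMe2)2O]3 (zerovalent platinum, cat.), t-Bu3P (cat.), THF, 0 °C → rt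
Reagents that add atoms: dimethyl(phenyl)silane, C[SiH](C)c1ccccc1
Why: Platinum-catalysed hydrosilylation of a terminal alkyne is a syn addition that places silicon on the terminal carbon, so the (E)-vinylsilane should form with the carbinol stereocentre untouched.

**Step 2**
Reactants: 2 (2S,3E)-4-[dimethyl(phenyl)silyl]but-3-en-2-ol
Product: 4 methyl (3S,4E)-3-[dimethyl(phenyl)silyl]hex-4-enoate, via mixed ketene acetal 3 (not isolated)
Conditions: MeC(OMe)3 (excess), EtCO2H (cat.), xylenes, 140 °C, MeOH distilled off
Reagents that add atoms: trimethyl orthoacetate, CC(OC)(OC)OC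
Why: The Johnson orthoester Claisen rearrangement (chair transition state, carbinol methyl equatorial) transfers the C–O stereocentre suprafacially to the silicon-bearing carbon (C4 of the target) and forms the (E)-propenyl group, the established entry to chiral (E)-crotylsilanes, so the (2S)-alcohol should give the (3S)-ester.

**Step 3**
Reactants: 4 methyl (3S,4E)-3-[dimethyl(phenyl)silyl]hex-4-enoate
Product: 5 (3S,4E)-3-[dimethyl(phenyl)silyl]-N-methoxy-N-methylhex-4-enamide
Conditions: MeNH(OMe)·HCl, i-PrMgCl, THF, −20 → 0 °C
Reagents that add atoms: N,O-dimethylhydroxylamine hydrochloride, CNOC.Cl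
Why: Weinreb amide formation by aminolysis of the unhindered methyl ester with ClMgN(OMe)Me is done at this stage because the same carbonyl carbon is flanked on both sides after step 7, and the non-acidic β-silyl stereocentre is retained.

**Step 4**
Reactants: 5 (3S,4E)-3-[dimethyl(phenyl)silyl]-N-methoxy-N-methylhex-4-enamide; 6 4-methylpent-4-enoic acid
Product: 8 (3R,4E)-3-[dimethyl(phenyl)silyl]-N-methoxy-N-methyl-2-(4-methylpent-4-enoyl)hex-4-enamide (mixture of C2 epimers), via acyl imidazolide 7 (not isolated)
Conditions: 6, 1,1'-carbonyldiimidazole, THF, rt; separately 5, LiN(i-Pr)2 (2.2 equiv), THF, −78 °C; then 7, −78 → −40 °C; AcOH quench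
Reagents that add atoms: 4-methylpent-4-enoic acid (compound 6), C=C(C)CCC(=O)O
Why: Claisen-type C-acylation of the lithium amide enolate by the acyl imidazolide should give the β-keto amide, the second equivalent of base taking up the more acidic product, while the silyl-bearing centre cannot epimerise (its descriptor changes only through CIP priorities).

**Step 5**
Reactants: 8 (3R,4E)-3-[dimethyl(phenyl)silyl]-N-methoxy-N-methyl-2-(4-methylpent-4-enoyl)hex-4-enamide
Product: 9 (2R)-2-[dimethyl(phenyl)silyl]-N-methoxy-N,4-dimethyl-7-oxocyclohept-3-ene-1-carboxamide (mixture of C1 epimers)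
Conditions: second-generation Hoveyda–Grubbs catalyst (H2IMes)Cl2Ru=CH(C6H4-2-O-i-Pr) (5 mol%), toluene (5 mM), 80 °C, argon purge
Reagents that add atoms: none
Why: Ring-closing metathesis between the 1,1-disubstituted alkene and the propenyl group should close the seven-membered ring and give the trisubstituted (necessarily Z) C5=C6 alkene with loss of propene, allylsilanes and 1,3-dicarbonyl groups being tolerated by ruthenium alkylidenes.

**Step 6**
Reactants: 9 (2R)-2-[dimethyl(phenyl)silyl]-N-methoxy-N,4-dimethyl-7-oxocyclohept-3-ene-1-carboxamide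
Product: 10 (3R)-3-[dimethyl(phenyl)silyl]-2-[methoxy(methyl)carbamoyl]-5-methylcyclohepta-1,4-dien-1-yl trifluoromethanesulfonate
Conditions: KN(SiMe3)2, THF, −78 °C; PhNTf2, −78 → 0 °C
Reagents that add atoms: N-phenylbis(trifluoromethanesulfonimide), O=S(=O)(N(c1ccccc1)S(=O)(=O)C(F)(F)F)C(F)(F)F
Why: Only the doubly activated C–H is removed, and O-sulfonylation of that enolate on the ketone oxygen should give the tetrasubstituted enol triflate regiospecifically, PhNTf2 being chosen because it does not activate the amide.

**Step 7**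
Reactants: 10 (3R)-3-[dimethyl(phenyl)silyl]-2-[methoxy(methyl)carbamoyl]-5-methylcyclohepta-1,4-dien-1-yl trifluoromethanesulfonate
Product: 11 (7R)-7-[dimethyl(phenyl)silyl]-N-methoxy-N,2,5-trimethylcyclohepta-1,5-diene-1-carboxamide
Conditions: MeZnCl, Pd(PPh3)4 (5 mol%, zerovalent palladium), THF, 50 °C
Reagents that add atoms: methylzinc chloride, C[Zn]Cl
Why: Negishi cross-coupling of the enol triflate should install the C8a methyl group without moving the double bond, the Weinreb amide and the allylsilane being inert to the organozinc reagent.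

**Step 8**
Reactants: 11 (7R)-7-[dimethyl(phenyl)silyl]-N-methoxy-N,2,5-trimethylcyclohepta-1,5-diene-1-carboxamide
Product: 12 1-{(7R)-7-[dimethyl(phenyl)silyl]-2,5-dimethylcyclohepta-1,5-dien-1-yl}prop-2-en-1-one
Conditions: CH2=CHMgBr, THF, 0 °C → rt; inverse quench into cold 1 M HCl
Reagents that add atoms: vinylmagnesium bromide, C=C[Mg]Br
Why: Grignard addition to the Weinreb amide stops at the chelated tetrahedral adduct, and the acidic inverse quench releases the vinyl ketone while keeping the liberated amine protonated so that it cannot add to the enone.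

**Step 9**
Reactants: 12 1-{(7R)-7-[dimethyl(phenyl)silyl]-2,5-dimethylcyclohepta-1,5-dien-1-yl}prop-2-en-1-one
Product: 13 (3aS)-3a,6-dimethyl-3,3a,4,5-tetrahydroazulen-1(2H)-one
Conditions: FeCl3 (anhydrous, 1.1 equiv), CH2Cl2, −50 → −20 °C; aq. NaHCO3
Reagents that add atoms: none
Why: FeCl3 binds the ketone oxygen of cross-conjugated dienone 12, and the resulting 3-oxidopentadienyl cation undergoes thermal conrotatory 4π-electrocyclisation (Nazarov cyclisation), which forms the C1–C8a bond and an oxyallyl cation spanning C2–C3–C3a. The closest known reaction type is the silicon-directed Nazarov cyclisation in its allylsilane form, in which a silyl group on the carbon attached to the α-carbon controls both the sense of conrotation and the position of the new double bond. The five-membered ring is closed in this 4π-electrocyclic mode, which in polar terms is an intramolecular anti-SE2' attack of the allylsilane terminus C8a on the activated vinyl ketone (a 5-endo closure that is allowed because it is pericyclic). The only new stereocentre, quaternary C8a, is set by torquoselectivity: the C4–Si bond stands pseudo-axial and parallel to the C3a=C8a π-orbitals (which also relieves allylic strain with the acyl group), and C1 bonds to C8a on the face anti to silicon, so the (R)-silane should give (S)-C8a. The step needs complete facial transfer and a single elimination mode, and silicon secures both: loss of the silyl group from the β-silyl cation at C3a should outrun proton loss toward C2 or a Wagner–Meerwein shift from the neighbouring quaternary carbon, places the alkene at C3a=C4 in conjugation with C5=C6, and erases the relay stereocentre. Protonation of the iron enolate at C2 on work-up then gives the conjugated dienone 13.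

**Step 10**
Reactants: 13 (3aS)-3a,6-dimethyl-3,3a,4,5-tetrahydroazulen-1(2H)-one
Product: 14 (3aS,8S,8aR)-8,8a-epoxy-3a,6-dimethyl-3,3a,4,5,8,8a-hexahydroazulen-1(2H)-one
Conditions: 30% H2O2, NaOH (cat.), MeOH, 0 °C
Reagents that add atoms: hydrogen peroxide, OO
Why: In this Weitz–Scheffer nucleophilic epoxidation hydroperoxide should add to C4, the β-carbon of the exocyclic enone (1,4-addition, because the δ-carbon C6 is fully substituted), on the face anti to the pseudo-axial C8a methyl group, and the enolate then closes the epoxide, so oxygen is placed on C4 and C3a trans to the methyl group while the electron-rich C5=C6 alkene is not attacked by the nucleophilic oxidant.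

**Step 11**
Reactants: 14 (3aS,8S,8aR)-8,8a-epoxy-3a,6-dimethyl-3,3a,4,5,8,8a-hexahydroazulen-1(2H)-one
Product: 15 (3aS,8S,8aS)-8-hydroxy-3a,6-dimethyl-3,3a,4,5,8,8a-hexahydroazulen-1(2H)-one
Conditions: SmI2 (2.2 equiv), THF/MeOH, −90 °C; pH 7 phosphate buffer
Reagents that add atoms: none
Why: Samarium diiodide reduction of an α,β-epoxy ketone (ketyl formation, cleavage of the Cα–O bond) leaves the C4–O bond and its configuration intact, and the samarium enolate should be protonated at C3a by samarium-bound methanol on the face that carries the C4 alkoxide and is anti to the C8a methyl group, which gives the trans ring fusion.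

**Step 12**
Reactants: 15 (3aS,8S,8aS)-8-hydroxy-3a,6-dimethyl-3,3a,4,5,8,8a-hexahydroazulen-1(2H)-one
Product: 16 (3R,3aS,4S,8aS)-6,8a-dimethyl-3-(propan-2-yl)-1,2,3,3a,4,7,8,8a-octahydroazulene-3,4-diol
Conditions: i-PrMgCl (3.5 equiv), LaCl3·2LiCl (1.1 equiv), THF, −78 → 0 °C; H2O
Reagents that add atoms: isopropylmagnesium chloride, CC(C)[Mg]Cl
Why: In this lanthanide-assisted Grignard 1,2-addition the pseudo-axial C8a methyl group (1,3 to the carbonyl carbon) and the metal chelate between the C4 alkoxide and the ketone both shield the methyl-bearing face, so the isopropyl group should enter from the face of H3a and give the tertiary alcohol cis to the methyl group, the lanthanum salt suppressing enolisation and hydride transfer.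

**Step 13**
Reactants: 16 (3R,3aS,4S,8aS)-6,8a-dimethyl-3-(propan-2-yl)-1,2,3,3a,4,7,8,8a-octahydroazulene-3,4-diol; 17 4-methoxybenzoyl chloride
Product: 18 (3R,3aS,4S,8aS)-3-hydroxy-6,8a-dimethyl-3-(propan-2-yl)-1,2,3,3a,4,7,8,8a-octahydroazulen-4-yl 4-methoxybenzoate (CNP0327211.1)
Conditions: 17 (1.3 equiv), Et3N, DMAP (cat.), CH2Cl2, 0 °C → rt
Reagents that add atoms: 4-methoxybenzoyl chloride (compound 17), COc1ccc(C(=O)Cl)cc1
Why: DMAP-catalysed acyl transfer should esterify the secondary allylic C4 hydroxyl and leave the hindered tertiary C3 hydroxyl untouched, so no protecting group is needed.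

**Compound list**

1 | (2S)-but-3-yn-2-ol | C[C@H](O)C#C | starting material
2 | (2S,3E)-4-[dimethyl(phenyl)silyl]but-3-en-2-ol | C[C@H](O)/C=C/[Si](C)(C)c1ccccc1 | intermediate
3 | {(1E,3S)-3-[(1-methoxyethenyl)oxy]but-1-en-1-yl}dimethyl(phenyl)silane (mixed ketene acetal) | C=C(OC)O[C@@H](C)/C=C/[Si](C)(C)c1ccccc1 | intermediate
4 | methyl (3S,4E)-3-[dimethyl(phenyl)silyl]hex-4-enoate | COC(=O)C[C@@H](/C=C/C)[Si](C)(C)c1ccccc1 | intermediate
5 | (3S,4E)-3-[dimethyl(phenyl)silyl]-N-methoxy-N-methylhex-4-enamide | CON(C)C(=O)C[C@@H](/C=C/C)[Si](C)(C)c1ccccc1 | intermediate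
6 | 4-methylpent-4-enoic acid | C=C(C)CCC(=O)O | starting material
7 | 1-(1H-imidazol-1-yl)-4-methylpent-4-en-1-one (acyl imidazolide) | C=C(C)CCC(=O)n1ccnc1 | intermediate
8 | (3R,4E)-3-[dimethyl(phenyl)silyl]-N-methoxy-N-methyl-2-(4-methylpent-4-enoyl)hex-4-enamide (C2 epimers) | CON(C)C(=O)C(C(=O)CCC(C)=C)[C@@H](/C=C/C)[Si](C)(C)c1ccccc1 | intermediate
9 | (2R)-2-[dimethyl(phenyl)silyl]-N-methoxy-N,4-dimethyl-7-oxocyclohept-3-ene-1-carboxamide (C1 epimers) | CON(C)C(=O)C1C(=O)CCC(C)=C[C@H]1[Si](C)(C)c1ccccc1 | intermediate
10 | (3R)-3-[dimethyl(phenyl)silyl]-2-[methoxy(methyl)carbamoyl]-5-methylcyclohepta-1,4-dien-1-yl trifluoromethanesulfonate | CON(C)C(=O)C1=C(OS(=O)(=O)C(F)(F)F)CCC(C)=C[C@H]1[Si](C)(C)c1ccccc1 | intermediate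
11 | (7R)-7-[dimethyl(phenyl)silyl]-N-methoxy-N,2,5-trimethylcyclohepta-1,5-diene-1-carboxamide | CON(C)C(=O)C1=C(C)CCC(C)=C[C@H]1[Si](C)(C)c1ccccc1 | intermediate
12 | 1-{(7R)-7-[dimethyl(phenyl)silyl]-2,5-dimethylcyclohepta-1,5-dien-1-yl}prop-2-en-1-one | C=CC(=O)C1=C(C)CCC(C)=C[C@H]1[Si](C)(C)c1ccccc1 | intermediate
13 | (3aS)-3a,6-dimethyl-3,3a,4,5-tetrahydroazulen-1(2H)-one | CC1=CC=C2C(=O)CC[C@]2(C)CC1 | intermediate
14 | (3aS,8S,8aR)-8,8a-epoxy-3a,6-dimethyl-3,3a,4,5,8,8a-hexahydroazulen-1(2H)-one | CC1=C[C@@H]2O[C@@]23C(=O)CC[C@]3(C)CC1 | intermediate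
15 | (3aS,8S,8aS)-8-hydroxy-3a,6-dimethyl-3,3a,4,5,8,8a-hexahydroazulen-1(2H)-one | O[C@H]1C=C(C)CC[C@@]2(C)CCC(=O)[C@H]12 | intermediate
16 | (3R,3aS,4S,8aS)-6,8a-dimethyl-3-(propan-2-yl)-1,2,3,3a,4,7,8,8a-octahydroazulene-3,4-diol | O[C@H]1C=C(C)CC[C@@]2(C)CC[C@@](O)(C(C)C)[C@H]12 | intermediate
17 | 4-methoxybenzoyl chloride | COc1ccc(C(=O)Cl)cc1 | starting material
18 | (3R,3aS,4S,8aS)-3-hydroxy-6,8a-dimethyl-3-(propan-2-yl)-1,2,3,3a,4,7,8,8a-octahydroazulen-4-yl 4-methoxybenzoate | COc1ccc(C(=O)O[C@H]2C=C(C)CC[C@@]3(C)CC[C@@](O)(C(C)C)[C@H]23)cc1 | target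

Total step count: 13. Longest linear sequence: 13 steps (1 → 18).

**Steps most likely to fail**

Step 9. The doubly allylic silane may be protodesilylated by adventitious HCl before ring closure, or the ring may close through a conformer whose C–Si bond is not aligned with the π-system. In either case part of the material cyclises without the anti-SE2' relay and the enantiomeric purity of 13 falls. The fallback replaces the stereochemical relay by a classical resolution; it sets out from diol 16 of insufficient enantiomeric purity and comes back to the route at 16. The secondary hydroxyl of 16 is esterified with (2S)-2-methoxy-2-phenylacetic acid (DCC, DMAP, CH2Cl2). This should give (3R,3aS,4S,8aS)-3-hydroxy-6,8a-dimethyl-3-(propan-2-yl)-1,2,3,3a,4,7,8,8a-octahydroazulen-4-yl (2S)-2-methoxy-2-phenylacetate F1, together with its diastereomer from the minor enantiomer, (3S,3aR,4R,8aR)-3-hydroxy-6,8a-dimethyl-3-(propan-2-yl)-1,2,3,3a,4,7,8,8a-octahydroazulen-4-yl (2S)-2-methoxy-2-phenylacetate F2. F1 is separated by chromatography or crystallisation and cleaved with K2CO3 in MeOH to return 16 as a single enantiomer.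

Step 11. The samarium enolate may be protonated from the wrong face (cis ring fusion), or the C4 alkoxide may be expelled from the enolate, which returns dienone 13. The fallback brings in the C4 oxygen as boron and sets C3a under equilibrating conditions; it sets out from 13 and comes back at 15. Copper-catalysed conjugate borylation of 13 (B2pin2, CuCl, Xantphos, NaOt-Bu, MeOH, THF) should add boron to C4 anti to the C8a methyl group, 1,4-addition being expected because C6 is fully substituted. The product is (3aS,8S,8aR)-3a,6-dimethyl-8-(4,4,5,5-tetramethyl-1,3,2-dioxaborolan-2-yl)-3,3a,4,5,8,8a-hexahydroazulen-1(2H)-one F3. Because a C–B bond is not a leaving group, C3a of F3 can be equilibrated with DBU toward the trans-fused ketone without elimination. Oxidation with NaBO3·4H2O in THF/H2O, which proceeds with retention at carbon, then gives 15.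

Step 12. The hindered ketone may be enolised, the isopropyl reagent may transfer hydride (reduction instead of addition), or the metal aldolate may open by retro-aldol cleavage. The fallback installs the C3 side chain in two steps with an sp2 nucleophile that cannot transfer hydride; it sets out from 15 and comes back at 16. Isopropenylmagnesium bromide with CeCl3 in THF at −78 °C should add with the same facial preference and give (3S,3aS,4S,8aS)-6,8a-dimethyl-3-(prop-1-en-2-yl)-1,2,3,3a,4,7,8,8a-octahydroazulene-3,4-diol F4. Hydrogenation with RhCl(PPh3)3 under H2 should saturate only the 1,1-disubstituted alkene and leave the trisubstituted ring alkene, giving 16.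

**Further compounds**

F1 | step 9 | (3R,3aS,4S,8aS)-3-hydroxy-6,8a-dimethyl-3-(propan-2-yl)-1,2,3,3a,4,7,8,8a-octahydroazulen-4-yl (2S)-2-methoxy-2-phenylacetate | CO[C@H](C(=O)O[C@H]1C=C(C)CC[C@@]2(C)CC[C@@](O)(C(C)C)[C@H]12)c1ccccc1
F2 | step 9 | (3S,3aR,4R,8aR)-3-hydroxy-6,8a-dimethyl-3-(propan-2-yl)-1,2,3,3a,4,7,8,8a-octahydroazulen-4-yl (2S)-2-methoxy-2-phenylacetate | CO[C@H](C(=O)O[C@@H]1C=C(C)CC[C@]2(C)CC[C@](O)(C(C)C)[C@@H]12)c1ccccc1
F3 | step 11 | (3aS,8S,8aR)-3a,6-dimethyl-8-(4,4,5,5-tetramethyl-1,3,2-dioxaborolan-2-yl)-3,3a,4,5,8,8a-hexahydroazulen-1(2H)-one | CC1(C)OB(OC1(C)C)[C@H]2C=C(C)CC[C@@]3(C)CCC(=O)[C@H]23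
F4 | step 12 | (3S,3aS,4S,8aS)-6,8a-dimethyl-3-(prop-1-en-2-yl)-1,2,3,3a,4,7,8,8a-octahydroazulene-3,4-diol | O[C@H]1C=C(C)CC[C@@]2(C)CC[C@@](O)(C(C)=C)[C@H]12
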